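## The problem

The target is a linear diarylheptanoid of the gingerol type. A seven-carbon chain carries the guaiacyl ring A on C1 and the syringyl ring B on C7, with a ketone at C3 and a hydroxyl at C5. No ring has to be closed, so the work lies in joining two different aryl ends to a C3–C5 aldol unit. C5 (R) is the only stereocentre and nothing else in the molecule can relay chirality to it, so it must come from a reagent, a catalyst or the chiral pool. In the saturated chain C5 sits between two methylene flanks (C4 and C6) that a reducing catalyst can hardly tell apart, and a free C3 carbonyl would turn any C5 ketone precursor into an enolised 1,3-diketone. The β-hydroxy ketone is the fragile part: acid or base with heat dehydrates it to the C4–C5 enone or cleaves it by retro-aldol reaction. It should therefore be unveiled last and gently, and the two electron-rich phenols should stay masked until the end. The feature that opens a way is that C6–C7 runs straight into ring B. If these two carbons are temporarily a triple bond, C5 becomes the carbonyl of an aryl ynone with a rod-like sp flank on one side and the sp3 C4 methylene on the other, a pair that a chiral transfer-hydrogenation catalyst can distinguish. The triple bond costs nothing to remove, because the hydrogenation that takes benzyl groups off the phenols saturates it as well.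

## Retrosynthesis

**16 to 15.** The last operation should be the release of the C3 carbonyl, so target 16 is traced back to dioxolane 15; only the two C3–O acetal bonds differ. A dioxolane is preferred to a dithiane, which would poison the Pd/C needed one step earlier, and to an open dimethyl acetal, which a β-alkoxy carbonyl compound loses easily by elimination. The precursor is no simpler in skeleton but is no longer an aldol, so it tolerates the preceding steps. The forward reaction has to be a hydrolysis mild enough to leave the β-hydroxy ketone alone.

**15 to 14.** No skeletal bond is cut. Four hydrogens are taken from C6–C7 and the two phenolic O–H bonds are replaced by O–benzyl bonds, which gives propargylic alcohol 14. This is preferred to any other phenol protection because one hydrogenation then does three jobs in the forward direction. C5 is not touched; its descriptor changes from S in 14 to R in 15 only because an alkynyl carbon outranks C4 whereas the saturated C6 does not. The forward step must saturate the alkyne without hydrogenolysis of the C5–O bond.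

**14 to 13.** The C5–H bond is cut, giving achiral ynone 13. Neighbouring options are weaker: reduction of a saturated C5 ketone would face two methylene flanks, and an acetate-type aldol forming C4–C5 has poor intrinsic facial control. The precursor carries no stereocentre, so the whole stereochemical problem is concentrated in one catalytic step. That step must select one carbonyl face and reduce 1,2 only.

**13 to 8 and 11.** The C5–C6 bond is cut between the acyl carbon and the alkyne, leading to Weinreb amide 8 and lithium acetylide 12, which is made in the flask from terminal alkyne 11. The cut divides the molecule into two halves of similar size, each holding one aryl ring. A cut at C6–C7 (arylation of a terminal ynone) would require a base-sensitive terminal ynone, and addition of 12 to an aldehyde followed by oxidation costs one more step. The forward reaction must stop at single addition, which the chelated Weinreb adduct ensures.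

**11 to 10 to 9.** The C6–C7 triple bond is cut back to the formyl group of aldehyde 10; C6 is the one carbon added in a diazophosphonate homologation. Aldehyde 10 is the benzyl ether of syringaldehyde 9. Ring B thus enters from a bulk aldehyde at the oxidation level in which it is sold.

**8 to 7 to 6.** Two functional-group changes follow: the amide goes back to ethyl ester 7 and the dioxolane to β-keto ester 6. The C3 carbonyl is masked at this stage because β-keto esters form dioxolanes readily and because a free 1,3-dicarbonyl would quench the acetylide later.

**6 to 3 and 4.** The C1–C2 bond is cut: γ-alkylation of dianion 5 of ethyl acetoacetate 4 with benzylic chloride 3. The neighbouring C2–C3 cut would need a homologated 3-arylpropanoyl unit, whereas the benzylic electrophile is one step from the alcohol. Compound 4 supplies C2 to C5 with the correct oxidation levels at C3 and C5.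

**3 to 2 to 1.** Chloride 3 comes from benzylic alcohol 2, and 2 from O-benzylvanillin 1 by hydride reduction. Both are routine changes on a purchasable aldehyde.

## Roads not taken

**Alternative 1:** The cut is C6–C7 and the stereocentre is bought.
- **Key step:** 4-benzyloxy-3,5-dimethoxybenzylmagnesium chloride (A1), with catalytic CuBr·SMe2, would open ethyl (S)-3,4-epoxybutanoate (A2) at its terminal carbon. This would give ethyl (3R)-5-(4-benzyloxy-3,5-dimethoxyphenyl)-3-hydroxypentanoate (A3).
- **Merits:** The C5 configuration comes from the chiral pool and the ring opening does not touch it. No asymmetric catalysis is needed, and A3 already has the oxygen pattern of C3 and C5.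
- **Weak points:** Electron-rich benzylic magnesium reagents such as A1 tend to dimerise by Wurtz coupling while they are formed. A2 has acidic α-hydrogens, so a basic organometallic can open it by β-elimination to a 4-hydroxycrotonate or attack the ester. After the key step the C1–C2 unit with ring A must still be attached to the ester carbon, which requires hydroxyl protection, a change of the acyl group and a homobenzylic organometallic, so the step count is no lower.
- **Comparison:** In stereochemical certainty this road is better than the chosen one, because it does not depend on how a catalyst behaves on a new substrate. The chosen plan offers in return two robust carbon–carbon couplings (steps 3 and 8) and a ring A unit that enters as the simple benzylic chloride 3. Apart from the acetal, all its masking groups leave in a hydrogenation that is needed anyway.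

**Alternative 2:** The cut is C2–C3, at the ketone itself.
- **Key step:** In an undivided cell with a sacrificial zinc anode, NiBr2(dme) with 4,4'-di-tert-butyl-2,2'-bipyridine would couple S-(pyridin-2-yl) (3R)-5-(4-benzyloxy-3,5-dimethoxyphenyl)-3-(tert-butyldimethylsilyloxy)pentanethioate (A4) with 1-(benzyloxy)-4-(2-iodoethyl)-2-methoxybenzene (A5). The product would be the silyl-protected, doubly benzylated ketone A6.
- **Merits:** It is the most convergent of the four plans. The ketone appears at its final oxidation level, so no C3 mask is needed, which saves the acetalisation and hydrolysis steps of the chosen route. The conditions are neutral.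
- **Weak points:** The coupling creates no stereocentre. C5 must already be enantiopure in A4, which presupposes a separate asymmetric step or a chiral-pool intermediate such as A3, so the stereochemical problem is only moved. A4 and A5 each need several steps. The acylnickel intermediate carries a β-silyloxy group and may eliminate or decarbonylate, and A5 may homocouple. The later desilylation of a β-silyloxy ketone invites the same elimination that threatens the target.
- **Comparison:** This road is better in convergence and in redox economy at C3. The chosen plan solves the stereocentre in a single step with a well-understood selectivity model, and all its bond-forming steps are classical.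

**Alternative 3:** The cut is C5–C6, with the stereocentre made during bond formation.
- **Key step:** The racemic 1-bromoalkyl benzoate A7 (C1 to C5, C3 as a 1,3-dithiane) would couple with 2-(4-benzyloxy-3,5-dimethoxyphenyl)ethylzinc bromide (A8) under NiBr2(dme) and a chiral bis(oxazoline) ligand. This would give the (R)-benzoate A9.
- **Merits:** Both enantiomers of A7 converge through a common radical, and one step creates a skeletal bond and the stereocentre together, which the chosen key step does not. The ligand differentiates oxygen from carbon at C5, so the similarity of the two chain arms is irrelevant.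
- **Weak points:** A7 is a moisture-sensitive α-bromo ester that must be made just before use. The dithiane sulfur can bind nickel and would poison Pd/C in the later debenzylation. Its removal needs soft electrophiles or oxidants that also attack the electron-rich guaiacyl and syringyl rings. A8 requires a multistep homologation of the ring B aldehyde, and A9 needs three separate deprotections (benzoate, dithiane, benzyl).
- **Comparison:** This road has the better bond and stereocentre economy in the key step, but a longer endgame with conflicting protecting groups. The chosen plan uses an acetal that is compatible with Pd/C and a hydrogenation that removes the alkyne and both benzyl groups at once.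

Key step: step 9

Assumption: the chain is numbered C1 (on guaiacyl ring A) to C7 (on syringyl ring B) throughout, and O-benzylvanillin 1 is bought as such. TsDPEN stands for N-(p-toluenesulfonyl)-1,2-diphenylethylenediamine.

## Route

Step 1
Reactants: 1 4-(benzyloxy)-3-methoxybenzaldehyde (O-benzylvanillin)
Product: 2 [4-(benzyloxy)-3-methoxyphenyl]methanol
Conditions: NaBH4 (0.6 equiv), MeOH/THF, 0 °C to rt
Reagents that add atoms: none
Why: Borohydride reduction of an aromatic aldehyde; the aryl benzyl and methyl ethers are inert to NaBH4.

Step 2
Reactants: 2 [4-(benzyloxy)-3-methoxyphenyl]methanol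
Product: 3 1-(benzyloxy)-4-(chloromethyl)-2-methoxybenzene
Conditions: SOCl2 (1.2 equiv), CH2Cl2, 0 °C to rt
Reagents that add atoms: thionyl chloride, O=S(Cl)Cl
Why: Chlorodehydroxylation of a benzylic alcohol through its chlorosulfite; the electron-rich benzylic position reacts readily, and the chloride is used soon after isolation.

Step 3
Reactants: 4 ethyl acetoacetate; 3 1-(benzyloxy)-4-(chloromethyl)-2-methoxybenzene
Product: 6 ethyl 5-[4-(benzyloxy)-3-methoxyphenyl]-3-oxopentanoate, via ethyl acetoacetate dianion 5 (not isolated)
Conditions: 4, NaH (1.1 equiv), THF, 0 °C; n-BuLi (1.05 equiv), 0 °C; then 3 (0.9 equiv), 0 °C to rt; aq. NH4Cl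
Reagents that add atoms: none
Why: Huckin–Weiler γ-alkylation of an acetoacetate dianion; the more basic terminal carbanion attacks the benzylic chloride in an SN2 reaction while the stabilised enolate stays unreactive, so the C1–C2 bond forms without α- or O-alkylation.

Step 4
Reactants: 6 ethyl 5-[4-(benzyloxy)-3-methoxyphenyl]-3-oxopentanoate
Product: 7 ethyl 2-(2-{2-[4-(benzyloxy)-3-methoxyphenyl]ethyl}-1,3-dioxolan-2-yl)acetate
Conditions: HOCH2CH2OH (5 equiv), p-TsOH·H2O (5 mol %), toluene, reflux, Dean–Stark trap
Reagents that add atoms: ethylene glycol, OCCO
Why: Acid-catalysed acetalisation with azeotropic removal of water, a standard protection of β-keto esters; the ester and the benzyl ether tolerate catalytic sulfonic acid.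

Step 5
Reactants: 7 ethyl 2-(2-{2-[4-(benzyloxy)-3-methoxyphenyl]ethyl}-1,3-dioxolan-2-yl)acetate
Product: 8 2-(2-{2-[4-(benzyloxy)-3-methoxyphenyl]ethyl}-1,3-dioxolan-2-yl)-N-methoxy-N-methylacetamide
Conditions: MeNH(OMe)·HCl (1.5 equiv), i-PrMgCl (3.0 equiv), THF, –20 to 0 °C; aq. NH4Cl
Reagents that add atoms: N,O-dimethylhydroxylamine hydrochloride, CNOC.Cl
Why: Direct ester aminolysis by the chloromagnesium amide of N,O-dimethylhydroxylamine (ester to Weinreb amide conversion); at low temperature the amide acts as a nucleophile and not as a base towards the hydrogens next to the acetal.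

Step 6
Reactants: 9 syringaldehyde (4-hydroxy-3,5-dimethoxybenzaldehyde)
Product: 10 4-(benzyloxy)-3,5-dimethoxybenzaldehyde
Conditions: BnBr (1.1 equiv), K2CO3 (1.5 equiv), DMF, 60 °C
Reagents that add atoms: benzyl bromide, BrCc1ccccc1
Why: Williamson ether synthesis; the flanked phenoxide is still alkylated cleanly by the reactive benzylic bromide in a dipolar aprotic solvent.

Step 7
Reactants: 10 4-(benzyloxy)-3,5-dimethoxybenzaldehyde
Product: 11 2-(benzyloxy)-5-ethynyl-1,3-dimethoxybenzene
Conditions: dimethyl (1-diazo-2-oxopropyl)phosphonate (1.3 equiv), K2CO3 (2 equiv), MeOH, 0 °C to rt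
Reagents that add atoms: dimethyl (1-diazo-2-oxopropyl)phosphonate, COP(=O)(OC)C(=[N+]=[N-])C(C)=O
Why: Seyferth–Gilbert homologation in the Ohira–Bestmann variant; methanolysis frees the diazomethylphosphonate anion, olefination gives a diazoalkene, and loss of N2 with a 1,2-hydrogen shift gives the alkyne. The mild carbonate base suits a non-enolisable aryl aldehyde.

Step 8
Reactants: 11 2-(benzyloxy)-5-ethynyl-1,3-dimethoxybenzene; 8 2-(2-{2-[4-(benzyloxy)-3-methoxyphenyl]ethyl}-1,3-dioxolan-2-yl)-N-methoxy-N-methylacetamide
Product: 13 4-[4-(benzyloxy)-3,5-dimethoxyphenyl]-1-(2-{2-[4-(benzyloxy)-3-methoxyphenyl]ethyl}-1,3-dioxolan-2-yl)but-3-yn-2-one, via lithium arylacetylide 12 (not isolated)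
Conditions: 11 (1.2 equiv), n-BuLi (1.15 equiv), THF, –78 °C; then 8, –78 to 0 °C; inverse quench into cold aq. NH4Cl
Reagents that add atoms: none
Why: Weinreb ketone synthesis with a lithium acetylide; the chelated tetrahedral adduct persists until the quench, so only one acetylide adds and the C5–C6 bond is formed. The cold inverse quench keeps the liberated amine from adding to the ynone.

Step 9
Reactants: 13 4-[4-(benzyloxy)-3,5-dimethoxyphenyl]-1-(2-{2-[4-(benzyloxy)-3-methoxyphenyl]ethyl}-1,3-dioxolan-2-yl)but-3-yn-2-one
Product: 14 (2S)-4-[4-(benzyloxy)-3,5-dimethoxyphenyl]-1-(2-{2-[4-(benzyloxy)-3-methoxyphenyl]ethyl}-1,3-dioxolan-2-yl)but-3-yn-2-ol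
Conditions: Ru[(S,S)-TsDPEN](p-cymene) (2 mol %, preformed from RuCl[(S,S)-TsDPEN](p-cymene) and KOH), i-PrOH (0.1 M), 25 °C
Reagents that add atoms: none
Why: This is a Noyori–Ikariya asymmetric transfer hydrogenation, whose closest known use is the reduction of α,β-acetylenic ketones by Ru/TsDPEN complexes in 2-propanol. The 16-electron amido complex takes H2 from 2-propanol to become the 18-electron hydride RuH[(S,S)-TsDPEN](p-cymene), which passes the hydride from ruthenium to C5 and a proton from the ligand NH2 to the carbonyl oxygen in one six-membered outer-sphere transition state, the ketone never entering the coordination sphere. No ring is closed and no skeletal bond is made; the only new bond is C5–H. The C5 stereocentre is set by the catalyst alone: the rod-like arylethynyl group takes the place near the η6-cymene that an aryl group takes in aryl ketone reductions, the sp3 C4 methylene points away, and the (S,S) ligand is expected to expose the face that leads to the S carbinol. The step needs enantioface selectivity and 1,2- over 1,4-selectivity; the first rests on the large shape difference between the linear sp substituent and the branched sp3 one, the second on the polar hydride/proton transfer, which does not touch the triple bond. The dioxolane keeps C3 from acting as a second carbonyl or as part of an enolised 1,3-diketone, and the base-free medium protects the acidic C4 hydrogens. Because a conjugated ynone is a strong hydride acceptor, the equilibrium with acetone should lie on the product side, so the reverse reaction should not erode the enantiomeric purity.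

Step 10
Reactants: 14 (2S)-4-[4-(benzyloxy)-3,5-dimethoxyphenyl]-1-(2-{2-[4-(benzyloxy)-3-methoxyphenyl]ethyl}-1,3-dioxolan-2-yl)but-3-yn-2-ol
Product: 15 (2R)-4-(4-hydroxy-3,5-dimethoxyphenyl)-1-{2-[2-(4-hydroxy-3-methoxyphenyl)ethyl]-1,3-dioxolan-2-yl}butan-2-ol
Conditions: H2 (1 atm), 10% Pd/C, EtOAc/EtOH, rt
Reagents that add atoms: none
Why: Heterogeneous catalytic hydrogenation with hydrogenolysis; Pd/C saturates the C6–C7 triple bond and cleaves both aryl benzyl ethers in one operation, while the neutral medium keeps the dioxolane. C5 is not touched; its descriptor changes from S to R only because C6 loses its priority over C4.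

Step 11
Reactants: 15 (2R)-4-(4-hydroxy-3,5-dimethoxyphenyl)-1-{2-[2-(4-hydroxy-3-methoxyphenyl)ethyl]-1,3-dioxolan-2-yl}butan-2-ol
Product: 16 (5R)-5-hydroxy-7-(4-hydroxy-3,5-dimethoxyphenyl)-1-(4-hydroxy-3-methoxyphenyl)heptan-3-one
Conditions: pyridinium p-toluenesulfonate (0.2 equiv), acetone/H2O (9:1), rt to 40 °C
Reagents that add atoms: water, O
Why: Mildly acid-catalysed acetal hydrolysis assisted by exchange with acetone; the weakly acidic pyridinium salt should free the C3 ketone without dehydrating the β-hydroxy ketone, so the C5 hydroxyl and its configuration are retained.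

## Compound list

1 | 4-(benzyloxy)-3-methoxybenzaldehyde (O-benzylvanillin) | COc1cc(C=O)ccc1OCc1ccccc1 | starting material
2 | [4-(benzyloxy)-3-methoxyphenyl]methanol | COc1cc(CO)ccc1OCc1ccccc1 | intermediate
3 | 1-(benzyloxy)-4-(chloromethyl)-2-methoxybenzene | COc1cc(CCl)ccc1OCc1ccccc1 | intermediate
4 | ethyl acetoacetate | CCOC(=O)CC(C)=O | starting material
5 | ethyl acetoacetate dianion (sodium lithium salt) | [Na+].[Li+].[CH2-]C(=O)[CH-]C(=O)OCC | intermediate (not isolated)
6 | ethyl 5-[4-(benzyloxy)-3-methoxyphenyl]-3-oxopentanoate | CCOC(=O)CC(=O)CCc1ccc(OCc2ccccc2)c(OC)c1 | intermediate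
7 | ethyl 2-(2-{2-[4-(benzyloxy)-3-methoxyphenyl]ethyl}-1,3-dioxolan-2-yl)acetate | CCOC(=O)CC1(CCc2ccc(OCc3ccccc3)c(OC)c2)OCCO1 | intermediate
8 | 2-(2-{2-[4-(benzyloxy)-3-methoxyphenyl]ethyl}-1,3-dioxolan-2-yl)-N-methoxy-N-methylacetamide | CON(C)C(=O)CC1(CCc2ccc(OCc3ccccc3)c(OC)c2)OCCO1 | intermediate
9 | syringaldehyde (4-hydroxy-3,5-dimethoxybenzaldehyde) | COc1cc(C=O)cc(OC)c1O | starting material
10 | 4-(benzyloxy)-3,5-dimethoxybenzaldehyde | COc1cc(C=O)cc(OC)c1OCc1ccccc1 | intermediate
11 | 2-(benzyloxy)-5-ethynyl-1,3-dimethoxybenzene | COc1cc(C#C)cc(OC)c1OCc1ccccc1 | intermediate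
12 | lithium [4-(benzyloxy)-3,5-dimethoxyphenyl]acetylide | [Li]C#Cc1cc(OC)c(OCc2ccccc2)c(OC)c1 | intermediate (not isolated)
13 | 4-[4-(benzyloxy)-3,5-dimethoxyphenyl]-1-(2-{2-[4-(benzyloxy)-3-methoxyphenyl]ethyl}-1,3-dioxolan-2-yl)but-3-yn-2-one | COc1cc(CCC2(CC(=O)C#Cc3cc(OC)c(OCc4ccccc4)c(OC)c3)OCCO2)ccc1OCc1ccccc1 | intermediate
14 | (2S)-4-[4-(benzyloxy)-3,5-dimethoxyphenyl]-1-(2-{2-[4-(benzyloxy)-3-methoxyphenyl]ethyl}-1,3-dioxolan-2-yl)but-3-yn-2-ol | COc1cc(CCC2(C[C@H](O)C#Cc3cc(OC)c(OCc4ccccc4)c(OC)c3)OCCO2)ccc1OCc1ccccc1 | intermediate
15 | (2R)-4-(4-hydroxy-3,5-dimethoxyphenyl)-1-{2-[2-(4-hydroxy-3-methoxyphenyl)ethyl]-1,3-dioxolan-2-yl}butan-2-ol | COc1cc(CCC2(C[C@H](O)CCc3cc(OC)c(O)c(OC)c3)OCCO2)ccc1O | intermediate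
16 | (5R)-5-hydroxy-7-(4-hydroxy-3,5-dimethoxyphenyl)-1-(4-hydroxy-3-methoxyphenyl)heptan-3-one | COc1cc(CCC(=O)C[C@H](O)CCc2cc(OC)c(O)c(OC)c2)ccc1O | target

## Step count and least certain steps

Total step count: 11. Longest linear sequence: 9 (steps 1 to 5 and 8 to 11); steps 6 and 7 form the ring B branch.

**Step 9 (key step).** The most likely failure is insufficient enantioface selectivity. The C4 methylene carries the fully substituted acetal carbon, and this neopentyl-like bulk may disturb the usual placement of the alkynyl and alkyl groups against the arene ligand. Traces of base could in addition cause conjugate addition of 2-propoxide to the ynone, or opening of the dioxolane by β-elimination. The fallback leaves catalysis for a stoichiometric chiral hydride donor, the Midland reduction. It sets out from ynone 13 and uses B-isopinocampheyl-9-borabicyclo[3.3.1]nonane prepared from (–)-α-pinene, with little or no solvent at rt. The hydride is transferred from the pinanyl group through a boat-like six-membered transition state in which the slim alkyne is the small substituent, and the S carbinol is expected. The fallback comes back to the route at 14 and makes no compound outside the list (entry F0).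

**Step 8.** Two processes threaten the acylation. The acetylide may deprotonate C4 of amide 8, and the resulting enolate can open the dioxolane by β-elimination. At the quench, the liberated N,O-dimethylhydroxylamine may add in conjugate fashion to the newly formed ynone. The fallback avoids the amide altogether. It sets out from ester 7, which i-Bu2AlH in CH2Cl2 at –78 °C should reduce to 2-(2-{2-[4-(benzyloxy)-3-methoxyphenyl]ethyl}-1,3-dioxolan-2-yl)acetaldehyde F1. Lithium acetylide 12 is then added to give the racemic propargylic alcohol F2, and F2 is oxidised with MnO2 in CH2Cl2. No amine is released on this way and the alkoxide adduct is not an electrophile. The fallback returns to the route at ynone 13.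

**Step 10.** On Pd/C the propargylic and then allylic C5–O bond may undergo hydrogenolysis. The allylic alcohol formed half-way may also isomerise to the saturated C5 ketone. Either process destroys the stereocentre. An acidic batch of catalyst could further strip the acetal in the alcohol solvent. The fallback separates the two tasks. It sets out from 14, which is hydrogenated homogeneously with RhCl(PPh3)3 and H2 in benzene/EtOH; this catalyst reduces carbon–carbon multiple bonds but does not cleave C–O bonds. The product is the saturated dibenzyl ether (2R)-4-[4-(benzyloxy)-3,5-dimethoxyphenyl]-1-(2-{2-[4-(benzyloxy)-3-methoxyphenyl]ethyl}-1,3-dioxolan-2-yl)butan-2-ol F3. Its benzyl ethers are then removed with H2 over Pd(OH)2/C in EtOAc, now beside an ordinary secondary alcohol. The fallback returns to the route at 15.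

**Step 5.** The chloromagnesium amide may act as a base instead of a nucleophile. Enolisation of ester 7 followed by β-elimination would open the dioxolane to a β-alkoxy enoate, and the hindered ester may react sluggishly. The fallback replaces aminolysis by hydrolysis and coupling. It sets out from 7, which is saponified with LiOH in THF/MeOH/H2O and acidified carefully to about pH 5 to give 2-(2-{2-[4-(benzyloxy)-3-methoxyphenyl]ethyl}-1,3-dioxolan-2-yl)acetic acid F4. The acid is activated with 1,1'-carbonyldiimidazole and treated with MeNH(OMe)·HCl. The fallback returns to the route at 8.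

The closing hydrolysis (step 11) is judged less uncertain than these four, because pyridinium p-toluenesulfonate is only weakly acidic and aldols of this type resist dehydration under such conditions at moderate temperature.

## Further compounds

F0 | step 9 | none | none
F1 | step 8 | 2-(2-{2-[4-(benzyloxy)-3-methoxyphenyl]ethyl}-1,3-dioxolan-2-yl)acetaldehyde | COc1cc(CCC2(CC=O)OCCO2)ccc1OCc1ccccc1
F2 | step 8 | racemic 4-[4-(benzyloxy)-3,5-dimethoxyphenyl]-1-(2-{2-[4-(benzyloxy)-3-methoxyphenyl]ethyl}-1,3-dioxolan-2-yl)but-3-yn-2-ol | COc1cc(CCC2(CC(O)C#Cc3cc(OC)c(OCc4ccccc4)c(OC)c3)OCCO2)ccc1OCc1ccccc1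
F3 | step 10 | (2R)-4-[4-(benzyloxy)-3,5-dimethoxyphenyl]-1-(2-{2-[4-(benzyloxy)-3-methoxyphenyl]ethyl}-1,3-dioxolan-2-yl)butan-2-ol | COc1cc(CCC2(C[C@H](O)CCc3cc(OC)c(OCc4ccccc4)c(OC)c3)OCCO2)ccc1OCc1ccccc1
F4 | step 5 | 2-(2-{2-[4-(benzyloxy)-3-methoxyphenyl]ethyl}-1,3-dioxolan-2-yl)acetic acid | COc1cc(CCC2(CC(=O)O)OCCO2)ccc1OCc1ccccc1
A1 | alternative 1 | 4-benzyloxy-3,5-dimethoxybenzylmagnesium chloride | COc1cc(C[Mg]Cl)cc(OC)c1OCc1ccccc1
A2 | alternative 1 | ethyl (S)-3,4-epoxybutanoate | CCOC(=O)C[C@H]1CO1
A3 | alternative 1 | ethyl (3R)-5-(4-benzyloxy-3,5-dimethoxyphenyl)-3-hydroxypentanoate | CCOC(=O)C[C@H](O)CCc1cc(OC)c(OCc2ccccc2)c(OC)c1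
A4 | alternative 2 | S-(pyridin-2-yl) (3R)-5-(4-benzyloxy-3,5-dimethoxyphenyl)-3-(tert-butyldimethylsilyloxy)pentanethioate | O=C(Sc1ccccn1)C[C@H](O[Si](C)(C)C(C)(C)C)CCc1cc(OC)c(OCc2ccccc2)c(OC)c1
A5 | alternative 2 | 1-(benzyloxy)-4-(2-iodoethyl)-2-methoxybenzene | COc1cc(CCI)ccc1OCc1ccccc1
A6 | alternative 2 | (5R)-1-(4-benzyloxy-3-methoxyphenyl)-7-(4-benzyloxy-3,5-dimethoxyphenyl)-5-(tert-butyldimethylsilyloxy)heptan-3-one | COc1cc(CCC(=O)C[C@H](O[Si](C)(C)C(C)(C)C)CCc2cc(OC)c(OCc3ccccc3)c(OC)c2)ccc1OCc1ccccc1
A7 | alternative 3 | racemic 1-bromo-2-(2-{2-[4-(benzyloxy)-3-methoxyphenyl]ethyl}-1,3-dithian-2-yl)ethyl benzoate | COc1cc(CCC2(CC(Br)OC(=O)c3ccccc3)SCCCS2)ccc1OCc1ccccc1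
A8 | alternative 3 | 2-(4-benzyloxy-3,5-dimethoxyphenyl)ethylzinc bromide | COc1cc(CC[Zn]Br)cc(OC)c1OCc1ccccc1
A9 | alternative 3 | (2R)-4-(4-benzyloxy-3,5-dimethoxyphenyl)-1-(2-{2-[4-(benzyloxy)-3-methoxyphenyl]ethyl}-1,3-dithian-2-yl)butan-2-yl benzoate | COc1cc(CCC2(C[C@H](OC(=O)c3ccccc3)CCc3cc(OC)c(OCc4ccccc4)c(OC)c3)SCCCS2)ccc1OCc1ccccc1
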